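**Numbering used throughout.** Ring carbons C5–C10; C14 = methyl on C10; C1=C2 = vinyl on C10; C4(=C3)–C15H2OH = arm on C5; lactone O on C6, C12 = lactone carbonyl, C11 on C7, C13 = exocyclic methylene. β = ring face of the C10 methyl, α = the other face.

## Analysis of the target

The target is a monocyclic elemane-type lactone: a cyclohexane (C5–C10) fused trans at C6/C7 to an α-methylene-γ-butyrolactone (O on C6, C12=O, C11=C13). The ring carries five stereocentres. C5 (β arm), C6 (α oxygen), C7 (β C11) and C8 (α acyloxy) hold their substituents equatorially in alternating sense, and quaternary C10 holds an axial β-methyl (C14) and an equatorial α-vinyl group (C1=C2). A sixth stereocentre sits in the (R)-3-hydroxy-2-methylpropanoyl group on O8. Sensitive groups are the α-methylene lactone (Michael acceptor, base-labile), the β-hydroxy ester, two free primary hydroxyls and three terminal alkenes of similar kind. The hard points are the quaternary C10 next to the tertiary C5 with a fixed cis relation of methyl and arm, and telling apart the alkenes and the two primary alcohols. The strategy rests on one feature: C9 is a bare CH2 between C10 and the oxygenated C8, and the C10 methyl is cis to the C5 arm. C14 can therefore be carried to the β face of a C9=C10 alkene by an 8β-hydroxyl as a cyclopropane, and the C9–C14 bond can be cut afterwards to leave C9H2 and the C10 methyl. The C8 carbinol is a disposable control element and is reset at the end.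

## Retrosynthetic reasoning

Target 43 is traced to its bis-silyl ether 42, so that the two primary hydroxyls stay masked until the last step.

The C8–O ester bond is cut next, giving alcohol 38 and acid 41 (from 39 through 40). The cut is made with inversion, because hydride reduction of a C8 ketone in this ring can only come from the α face (the β-axial path is blocked by the axial C10 methyl) and so gives the 8β-alcohol. An SN2 esterification turns this into the required 8α-ester.

The exocyclic C11=C13 alkene is removed (38 to 35), and the 8β-alcohol 35 is traced to ketone 34. The methylene lactone is placed late because it would not survive the cuprate, ylide and hydride steps before it.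

The C1=C2 vinyl group is traced through aldehyde 33 and alcohol 32 to the silyloxymethyl ketone 31. C1 is kept as CH2O-silyl until the cyclopropane is opened, since a vinyl group on C10 would stabilise a C10 radical and divert the ring opening to the endocyclic bond.

The C10 methyl of 31 is traced to cyclopropyl ketone 30 by reconnecting C9–C14. In the forward sense a ketyl at C8 cuts the cyclopropane bond that overlaps the carbonyl π system. Ketone 30 comes from carbinol 29.

The cyclopropane of 29 is cut at C10–C14 and C9–C14, giving cyclohexenol 26 and diiodomethane 27. This is the key disconnection: the 8β-oxygen fixes the face, so C14 arrives cis to the C5 arm.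

Alcohol 26 is traced to enone 25, and the C9=C10 bond of 25 is cut to give 1,5-diketone 23 (aldol condensation). C5 and C7, the two epimerisable centres flanking the lactone, sit in their equatorial, thermodynamically preferred positions in 25.

The C10–C1 bond of 23 is cut, giving acid 19 and stannane 21 (from 20). Acid 19 comes from imide 17.

The C7–C8 bond of 17 is cut, giving butenolide 14 and an acetyl anion equivalent made from 15. The forward conjugate addition must come anti to the C6 substituent, which sets the trans lactone.

Butenolide 14 is opened at C7=C11 (ring-closing metathesis) to acrylate 13, made from aldol 11 and 12.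

The C5–C6 bond of 11 is cut, giving imide 8 and acrolein 9. A deconjugative syn aldol sets C5 and C6 in one step and produces the C4=C3 arm alkene.

Imide 8 comes from acid 5 and auxiliary 6; acid 5 from ester 4, made from ketone 2 and phosphonate 3; ketone 2 from hydroxyacetone 1.

## Alternatives that were turned down

Alternative 1: The C5–C6 bond is cut. In the forward step Me2AlCl activates the C6 aldehyde of open-chain aldehyde A1, C5 of the 2-methylpropenyl group attacks it while a methyl hydrogen passes to oxygen, and cyclohexanol A2 results.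
- For: one step closes the ring and sets C5 and C6 through a chair with the isopropenyl and hydroxyl groups trans, as in the citronellal-to-isopulegol pattern. The vinyl group is already in place, so no late C1 chemistry is needed; on this point it is stronger than the chosen route.
- Against: the quaternary C10 must be built in an open chain with a defined 1,3-relation to C8 across the C9 methylene, for which there is no good handle. In the ene chair, methyl and vinyl on C10 differ little in size, so the C5/C10 relation is weakly controlled. A2 carries a plain isopropenyl group, so C15 must later be oxidised in the presence of other allylic positions.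
- Comparison: the chosen route sets C10 last, on a rigid ring, by intramolecular delivery, and carries the C15 oxygen from the first step.

Alternative 2: The C6–C7 and O–C12 bonds are cut. In the forward step CrCl2 turns the allylic bromide of A3 into an allylchromium that adds to the C6 aldehyde through C7, and the alkoxide closes the lactone to give A4.
- For: it is the most convergent plan. Both rings, C6, C7 and the α-methylene lactone form in one operation, and C8 already has the α configuration, so late methylenation and inversion are not needed. In end-game step economy it is clearly stronger.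
- Against: A3 needs the C5/C10 pair set in an open chain, and C5 carries a formyl group next to an alkene-bearing carbon, which epimerises and conjugates easily. The trans ring fusion depends on a chair-like addition within a six-membered ring closure, where cis-fused lactones are a common outcome.
- Comparison: the chosen route gives stepwise, checkable control of each centre on a ring and uses robust intermediates.

Alternative 3: The C9–C10 bond is cut. Anodic oxidation of the silyl enol ether of A5 gives a radical cation, C10 of the (Z)-allylsilane attacks C9, and loss of silicon releases the vinyl group to give A6, which is the same compound as 34 of the route.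
- For: the quaternary centre and the carbocycle form together on a preformed lactone, and the vinyl group appears directly. It would save the six steps between 26 and 34 and is stronger on step count.
- Against: the C10 configuration depends on how a chair-like transition state tells methyl from the silylmethyl-bearing alkene arm, and on a single (Z)-trisubstituted allylsilane made next to the C5 stereocentre. The electron-rich arm alkene may compete at the anode.
- Comparison: the chosen route offers a facial outcome that follows from coordination geometry, with ordinary reagents.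

Key step: step 14

Remark: (tributylstannyl)methanol 20 and 1-chloro-N,N,2-trimethylprop-1-en-1-amine are taken as purchasable; in step 13 the enone double bond is assumed to act as the larger carbonyl substituent toward the oxazaborolidine.

## Route

Step 1
Reactants: 1 hydroxyacetone (1-hydroxypropan-2-one)
Product: 2 1-[(tert-butyldiphenylsilyl)oxy]propan-2-one
Conditions: TBDPSCl, imidazole, CH2Cl2, 0 °C to rt
Reagents that add atoms: tert-butyl(chloro)diphenylsilane, CC(C)(C)[Si](Cl)(c1ccccc1)c1ccccc1
Why: Silyl ether formation on a primary alcohol; the robust TBDPS group is chosen because this oxygen (C15) is carried to the last step.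

Step 2
Reactants: 2 1-[(tert-butyldiphenylsilyl)oxy]propan-2-one; 3 triethyl phosphonoacetate
Product: 4 ethyl (E)-4-[(tert-butyldiphenylsilyl)oxy]-3-methylbut-2-enoate
Conditions: NaH, THF, 0 °C to rt
Reagents that add atoms: none
Why: Horner–Wadsworth–Emmons olefination of an activated α-silyloxy ketone; the E isomer (ester trans to the larger CH2OSi group) should predominate and any Z isomer is removed by chromatography.

Step 3
Reactants: 4 ethyl (E)-4-[(tert-butyldiphenylsilyl)oxy]-3-methylbut-2-enoate
Product: 5 (E)-4-[(tert-butyldiphenylsilyl)oxy]-3-methylbut-2-enoic acid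
Conditions: LiOH, THF/MeOH/H2O, rt; then 1 M HCl
Reagents that add atoms: lithium hydroxide, [Li+].[OH-]
Why: Ester saponification; the primary TBDPS ether is stable to aqueous LiOH at room temperature.

Step 4
Reactants: 5 (E)-4-[(tert-butyldiphenylsilyl)oxy]-3-methylbut-2-enoic acid; 6 (R)-4-benzyl-1,3-oxazolidin-2-one
Product: 8 (R)-4-benzyl-3-{(E)-4-[(tert-butyldiphenylsilyl)oxy]-3-methylbut-2-enoyl}-1,3-oxazolidin-2-one, via mixed pivalic anhydride 7 (not isolated)
Conditions: t-BuCOCl, Et3N, THF, −20 °C; then LiCl, 6, rt
Reagents that add atoms: none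
Why: N-Acylation of the oxazolidinone through a mixed anhydride; the hindered pivaloyl carbonyl directs attack to the enoyl carbonyl.

Step 5
Reactants: 8 (R)-4-benzyl-3-{(E)-4-[(tert-butyldiphenylsilyl)oxy]-3-methylbut-2-enoyl}-1,3-oxazolidin-2-one; 9 acrolein (prop-2-enal)
Product: 11 (R)-4-benzyl-3-[(2R,3S)-2-{3-[(tert-butyldiphenylsilyl)oxy]prop-1-en-2-yl}-3-hydroxypent-4-enoyl]-1,3-oxazolidin-2-one (acyl C2 = C5; acyl C3 = C6), via boron dienolate 10 (not isolated)
Conditions: Bu2BOTf, Et3N, CH2Cl2, −78 to 0 °C; 9, −78 to 0 °C; pH 7 buffer, MeOH, H2O2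
Reagents that add atoms: none
Why: Evans boron aldol in its deconjugative form: γ-deprotonation of the methyl group cis to the carbonyl (the CH2OSi hydrogens are shielded by the silyl group) gives the (Z)-O-boron dienolate 10, which adds through its α-carbon in a chair Zimmerman–Traxler transition state. The (R)-benzyl auxiliary fixes the face, so C5 and C6 arise syn with the required absolute sense, and the alkene reappears as the C4=C3 arm.

Step 6
Reactants: 11 syn aldol adduct (as above); 12 acryloyl chloride
Product: 13 (R)-4-benzyl-3-[(2R,3S)-3-(acryloyloxy)-2-{3-[(tert-butyldiphenylsilyl)oxy]prop-1-en-2-yl}pent-4-enoyl]-1,3-oxazolidin-2-one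
Conditions: i-Pr2NEt, CH2Cl2, −78 to 0 °C
Reagents that add atoms: none
Why: O-Acylation of the secondary alcohol; the acrylate brings in C11 and C12 of the lactone, and low temperature with a hindered amine avoids elimination of the new β-acyloxy group.

Step 7
Reactants: 13 acrylate (as above)
Product: 14 (R)-4-benzyl-3-[(2R)-3-{[(tert-butyldiphenylsilyl)oxy]methyl}-2-[(2S)-5-oxo-2,5-dihydrofuran-2-yl]but-3-enoyl]-1,3-oxazolidin-2-one
Conditions: RuCl2(=CHPh)(H2IMes)(PCy3) (second-generation Grubbs catalyst), CH2Cl2, 40 °C
Reagents that add atoms: none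
Why: Ring-closing metathesis: the carbene loads on the monosubstituted C7 vinyl group and closes onto the acrylate to give the butenolide. The 1,1-disubstituted arm alkene could only close a four-membered ring with the C7 vinyl group and is left untouched.

Step 8
Reactants: 14 butenolide (as above); 15 ethyl vinyl ether (ethoxyethene)
Product: 17 (R)-4-benzyl-3-[(2R)-2-[(2S,3S)-3-acetyl-5-oxooxolan-2-yl]-3-{[(tert-butyldiphenylsilyl)oxy]methyl}but-3-enoyl]-1,3-oxazolidin-2-one, via enol ether 16 (not isolated)
Conditions: CH2=C(OEt)Li (from 15, t-BuLi, THF, −78 to 0 °C), CuBr·SMe2, THF, −78 °C; 14, −78 to −30 °C; then 1 M HCl, THF, 0 °C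
Reagents that add atoms: water, O
Why: Conjugate addition of an α-alkoxyvinyl cuprate (an acetyl anion equivalent) to the butenolide; attack anti to the C6 substituent sets C7 trans and so the trans lactone. Acidic work-up hydrolyses enol ether 16 to the methyl ketone (C8, C9); the imide and the silyl ether are inert to the cuprate.

Step 9
Reactants: 17 keto lactone imide (as above)
Product: 19 (2R)-2-[(2S,3S)-3-acetyl-5-oxooxolan-2-yl]-3-{[(tert-butyldiphenylsilyl)oxy]methyl}but-3-enoic acid, via peroxy acid 18 (not isolated)
Conditions: LiOH, H2O2, THF/H2O, 0 °C; Na2SO3; then 1 M HCl to pH 3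
Reagents that add atoms: hydrogen peroxide, OO
Why: Hydroperoxide cleavage of the N-acyloxazolidinone: the hydroperoxide anion attacks the exocyclic imide carbonyl, sulfite reduces peroxy acid 18, and any opened lactone recloses on acidification. The enolate of the C8 ketone is exocyclic to the lactone, so its C6–O bond is poorly aligned for β-elimination.

Step 10
Reactants: 20 (tributylstannyl)methanol
Product: 21 tert-butyldimethyl[(tributylstannyl)methoxy]silane
Conditions: TBSCl, imidazole, DMF, rt
Reagents that add atoms: tert-butyl(chloro)dimethylsilane, CC(C)(C)[Si](C)(C)Cl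
Why: Silyl ether formation; this gives the C1 unit as a transferable silyloxymethyl group on tin.

Step 11
Reactants: 19 keto lactone acid (as above); 21 tert-butyldimethyl[(tributylstannyl)methoxy]silane
Product: 23 (4S,5S)-4-acetyl-5-[(3R)-1-[(tert-butyldimethylsilyl)oxy]-4-{[(tert-butyldiphenylsilyl)oxy]methyl}-2-oxopent-4-en-3-yl]oxolan-2-one (1,5-diketone; carbonyls at C8 and C10), via acid chloride 22 (not isolated)
Conditions: 1-chloro-N,N,2-trimethylprop-1-en-1-amine, CH2Cl2, 0 °C; then 21, PdCl(CH2Ph)(PPh3)2, toluene, 60 °C
Reagents that add atoms: none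
Why: Neutral acid chloride formation followed by Stille acylation: acid chloride 22 adds oxidatively to zerovalent palladium, the oxygen-activated CH2OSi group transfers from tin in preference to butyl, and reductive elimination gives the α-silyloxy ketone. The base-free conditions protect the C5 centre (α to the new ketone and allylic) and the β-acyloxy ketone.

Step 12
Reactants: 23 1,5-diketone (as above)
Product: 25 cyclohexenone: trans-fused γ-lactone (O on C6; C12=O; C11H2 on C7) with C8 ketone and C9=C10 alkene; CH2OTBS on C10; 5β-[3-(tert-butyldiphenylsilyloxy)prop-1-en-2-yl]; H-5α H-6β H-7α, via β-hydroxy ketone 24 (not isolated)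
Conditions: pyrrolidine, AcOH, toluene, 50 °C
Reagents that add atoms: none
Why: Intramolecular aldol condensation: the enamine forms at the less hindered methyl ketone, and its C9 carbon attacks the more electrophilic α-silyloxy ketone C10 to close the six-membered ring. Loss of water from 24 gives the conjugated enone; buffered amine catalysis is chosen to keep the lactone from β-elimination, and C5 and C7 stay in their equatorial, thermodynamically preferred positions.

Step 13
Reactants: 25 cyclohexenone (as above)
Product: 26 cyclohex-9-en-8β-ol: as 25 but with 8β-hydroxyl (H-8α) in place of the ketone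
Conditions: 2-methyl-CBS-oxazaborolidine (enantiomer chosen for the C8 configuration of 26), catecholborane, toluene, −78 °C
Reagents that add atoms: none
Why: Corey–Bakshi–Shibata 1,2-reduction: with the enone double bond as the larger substituent, the chosen enantiomer of the catalyst delivers hydride to the α face of C8 and should give the pseudoaxial 8β-alcohol against the substrate's own preference for axial hydride attack. Catecholborane is used so that the arm alkene is not hydroborated.

Step 14
Reactants: 26 cyclohex-9-en-8β-ol (as above); 27 diiodomethane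
Product: 29 cyclopropane-fused carbinol: 9β,10β-methano (C14 β on C9 and C10) with 8β-OH and 10α-CH2OTBS; lactone and arm as in 26, via iodomethylzinc alkoxide 28 (not isolated)
Conditions: Et2Zn, CH2I2, CH2Cl2, −10 °C to rt
Reagents that add atoms: none
Why: Et2Zn deprotonates the 8β-hydroxyl and exchange with 27 gives the iodomethylzinc alkoxide 28. Within this complex CH2 is transferred to C9=C10 in one concerted, syn step through the butterfly transition state of the Simmons–Smith reaction, forming C9–C14 and C10–C14 together. The closest known reaction type is the hydroxyl-directed Simmons–Smith (Furukawa) cyclopropanation of cyclohex-2-en-1-ols, which gives cis-hydroxy bicyclo[4.1.0]heptanes. The three-membered ring closes by concerted [2+1] addition of the carbenoid carbon across the alkene, not by a stepwise cyclisation. Both new stereocentres, C9 and C10, are set by the 8β-oxygen: zinc is held on the β face, so C14 enters β and the CH2OTBS group on C10 ends α. The step needs β-facial selectivity and chemoselectivity over the C4=C3 arm; both come from coordination, because the arm has only a silyl ether nearby and can react only with free carbenoid, while the trisubstituted alkene next to the alkoxide reacts intramolecularly. The pseudoaxial 8β-oxygen on the lactone-locked half-chair sits directly over C9=C10, and the lactone and silyl ethers are inert to the reagent.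

Step 15
Reactants: 29 cyclopropane-fused carbinol (as above)
Product: 30 cyclopropyl ketone: as 29 with C8 ketone
Conditions: Dess–Martin periodinane, NaHCO3, CH2Cl2, 0 °C to rt
Reagents that add atoms: none
Why: Dess–Martin oxidation of a secondary alcohol under buffered, non-acidic conditions that leave the cyclopropylcarbinyl system and silyl ethers intact.

Step 16
Reactants: 30 cyclopropyl ketone (as above)
Product: 31 ketone with quaternary C10: 10β-methyl and 10α-CH2OTBS; C9H2; C8 ketone; lactone and arm unchanged
Conditions: SmI2, MeOH, DMPU, THF, −78 to 0 °C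
Reagents that add atoms: none
Why: Samarium ketyl fragmentation of an α-cyclopropyl ketone: the exocyclic C9–C14 bond overlaps the ketyl π system and cleaves, while the endocyclic C9–C10 bond lies near the nodal plane. The C14 radical is reduced and protonated to the methyl group and the samarium enolate is protonated at C9; this enolate points away from C7, so the lactone is not eliminated.

Step 17
Reactants: 31 silyloxymethyl ketone (as above)
Product: 32 primary alcohol: as 31 with 10α-CH2OH
Conditions: HF·pyridine, pyridine, THF, 0 °C
Reagents that add atoms: none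
Why: Selective desilylation: the primary TBS ether is cleaved much faster than the TBDPS ether under buffered fluoride.

Step 18
Reactants: 32 primary alcohol (as above)
Product: 33 keto aldehyde: as 31 with 10α-CHO
Conditions: Dess–Martin periodinane, NaHCO3, CH2Cl2, rt
Reagents that add atoms: none
Why: Dess–Martin oxidation of a neopentyl primary alcohol; the aldehyde has no α-hydrogen and cannot epimerise.

Step 19
Reactants: 33 keto aldehyde (as above)
Product: 34 vinyl ketone: 10β-methyl-10α-vinyl; C8 ketone; trans lactone; 5β-[3-(tert-butyldiphenylsilyloxy)prop-1-en-2-yl]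
Conditions: Ph3PCH3Br, KN(SiMe3)2, THF, −78 to 0 °C
Reagents that add atoms: methyltriphenylphosphonium bromide, C[P+](c1ccccc1)(c1ccccc1)c1ccccc1.[Br-]
Why: Wittig methylenation; one equivalent of ylide at low temperature should take the aldehyde in preference to the less electrophilic ring ketone. Enolisation of that ketone toward C7 cannot easily expel the lactone oxygen, because the C6–O bond is equatorial.

Step 20
Reactants: 34 vinyl ketone (as above)
Product: 35 8β-alcohol: as 34 with axial 8β-OH (H-8α)
Conditions: K[HB(s-Bu)3], THF, −78 °C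
Reagents that add atoms: none
Why: Hydride reduction with a bulky borohydride: the β-axial approach to C8 is blocked by the syn-axial C10 methyl, so hydride enters from the α side and gives the axial 8β-alcohol. The lactone is not reduced at −78 °C.

Step 21
Reactants: 35 8β-alcohol (as above)
Product: 38 α-methylene lactone 8β-alcohol: as 35 with C11=C13, via Mannich base 36 (not isolated), via ammonium iodide 37 (not isolated)
Conditions: LiN(i-Pr)2 (2.3 equiv), THF, −78 °C; CH2=NMe2+ I−, −78 °C to rt; then MeI, MeOH, rt; then aq NaHCO3, CH2Cl2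
Reagents that add atoms: N,N-dimethylmethyleneiminium iodide, C=[N+](C)C.[I-]
Why: α-Methylenation of a γ-lactone by Mannich aminomethylation of the lactone enolate (formed beside the C8 alkoxide) with Eschenmoser's salt, then quaternisation and base-induced elimination of trimethylamine. C11 is the only enolisable carbon left.

Step 22
Reactants: 39 methyl (R)-3-hydroxy-2-methylpropanoate
Product: 40 methyl (R)-3-[(tert-butyldimethylsilyl)oxy]-2-methylpropanoate
Conditions: TBSCl, imidazole, CH2Cl2, rt
Reagents that add atoms: tert-butyl(chloro)dimethylsilane, CC(C)(C)[Si](C)(C)Cl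
Why: Silyl protection of the primary hydroxyl so that the acid can be used as the Mitsunobu nucleophile.

Step 23
Reactants: 40 methyl (R)-3-[(tert-butyldimethylsilyl)oxy]-2-methylpropanoate
Product: 41 (R)-3-[(tert-butyldimethylsilyl)oxy]-2-methylpropanoic acid
Conditions: LiOH, THF/H2O, 0 °C to rt; then 1 M HCl to pH 4
Reagents that add atoms: lithium hydroxide, [Li+].[OH-]
Why: Saponification under mild conditions; kept cold to avoid epimerisation or β-elimination of the silyloxy group.

Step 24
Reactants: 38 α-methylene lactone 8β-alcohol (as above); 41 (R)-3-[(tert-butyldimethylsilyl)oxy]-2-methylpropanoic acid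
Product: 42 bis-silyl ether of the target: 8α-[(R)-3-(tert-butyldimethylsilyloxy)-2-methylpropanoyloxy] and 15-O-TBDPS
Conditions: PPh3, DIAD, toluene, 0 °C to rt
Reagents that add atoms: none
Why: Mitsunobu esterification: the axial 8β-oxyphosphonium is displaced by the carboxylate from the open α side, giving the equatorial 8α-ester with inversion.

Step 25
Reactants: 42 bis-silyl ether (as above)
Product: 43 target: 8α-[(R)-3-hydroxy-2-methylpropanoyloxy]-15-hydroxy elemanolide with C1=C2, C4=C3 and C11=C13 alkenes and 12,6α-lactone
Conditions: HF·pyridine, pyridine, THF, 0 °C to rt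
Reagents that add atoms: none
Why: Fluoride desilylation of both primary silyl ethers under buffered, weakly acidic conditions that spare the α-methylene lactone and the ester.

## Compound list

1 | hydroxyacetone (1-hydroxypropan-2-one) | CC(=O)CO | starting material
2 | 1-[(tert-butyldiphenylsilyl)oxy]propan-2-one | CC(=O)CO[Si](c1ccccc1)(c1ccccc1)C(C)(C)C | intermediate
3 | triethyl phosphonoacetate | CCOC(=O)CP(=O)(OCC)OCC | starting material
4 | ethyl (E)-4-[(tert-butyldiphenylsilyl)oxy]-3-methylbut-2-enoate | CCOC(=O)/C=C(C)/CO[Si](c1ccccc1)(c1ccccc1)C(C)(C)C | intermediate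
5 | (E)-4-[(tert-butyldiphenylsilyl)oxy]-3-methylbut-2-enoic acid | OC(=O)/C=C(C)/CO[Si](c1ccccc1)(c1ccccc1)C(C)(C)C | intermediate
6 | (R)-4-benzyl-1,3-oxazolidin-2-one | O=C1N[C@H](Cc2ccccc2)CO1 | starting material
7 | mixed pivalic anhydride of 5 | CC(C)(C)C(=O)OC(=O)/C=C(C)/CO[Si](c1ccccc1)(c1ccccc1)C(C)(C)C | intermediate
8 | (R)-4-benzyl-3-{(E)-4-[(tert-butyldiphenylsilyl)oxy]-3-methylbut-2-enoyl}-1,3-oxazolidin-2-one | O=C(/C=C(C)/CO[Si](c1ccccc1)(c1ccccc1)C(C)(C)C)N1C(=O)OC[C@H]1Cc1ccccc1 | intermediate
9 | acrolein (prop-2-enal) | C=CC=O | starting material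
10 | (Z)-O-dibutylboryl dienolate of 8 | CCCCB(CCCC)O/C(=C\C(=C)CO[Si](c1ccccc1)(c1ccccc1)C(C)(C)C)N1C(=O)OC[C@H]1Cc1ccccc1 | intermediate
11 | (R)-4-benzyl-3-[(2R,3S)-2-{3-[(tert-butyldiphenylsilyl)oxy]prop-1-en-2-yl}-3-hydroxypent-4-enoyl]-1,3-oxazolidin-2-one | C=C[C@H](O)[C@@H](C(=C)CO[Si](c1ccccc1)(c1ccccc1)C(C)(C)C)C(=O)N1C(=O)OC[C@H]1Cc1ccccc1 | intermediate
12 | acryloyl chloride | C=CC(=O)Cl | starting material
13 | (R)-4-benzyl-3-[(2R,3S)-3-(acryloyloxy)-2-{3-[(tert-butyldiphenylsilyl)oxy]prop-1-en-2-yl}pent-4-enoyl]-1,3-oxazolidin-2-one | C=CC(=O)O[C@@H](C=C)[C@@H](C(=C)CO[Si](c1ccccc1)(c1ccccc1)C(C)(C)C)C(=O)N1C(=O)OC[C@H]1Cc1ccccc1 | intermediate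
14 | (R)-4-benzyl-3-[(2R)-3-{[(tert-butyldiphenylsilyl)oxy]methyl}-2-[(2S)-5-oxo-2,5-dihydrofuran-2-yl]but-3-enoyl]-1,3-oxazolidin-2-one | O=C1O[C@@H](C=C1)[C@@H](C(=C)CO[Si](c1ccccc1)(c1ccccc1)C(C)(C)C)C(=O)N1C(=O)OC[C@H]1Cc1ccccc1 | intermediate
15 | ethyl vinyl ether (ethoxyethene) | C=COCC | starting material
16 | 1-ethoxyvinyl adduct of 14 (enol ether at C8; C5 R, C6 S, C7 S) | O=C1C[C@H](C(=C)OCC)[C@H](O1)[C@@H](C(=C)CO[Si](c1ccccc1)(c1ccccc1)C(C)(C)C)C(=O)N1C(=O)OC[C@H]1Cc1ccccc1 | intermediate
17 | (R)-4-benzyl-3-[(2R)-2-[(2S,3S)-3-acetyl-5-oxooxolan-2-yl]-3-{[(tert-butyldiphenylsilyl)oxy]methyl}but-3-enoyl]-1,3-oxazolidin-2-one | O=C1C[C@H](C(C)=O)[C@H](O1)[C@@H](C(=C)CO[Si](c1ccccc1)(c1ccccc1)C(C)(C)C)C(=O)N1C(=O)OC[C@H]1Cc1ccccc1 | intermediate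
18 | peroxy acid corresponding to 19 | O=C1C[C@H](C(C)=O)[C@H](O1)[C@@H](C(=C)CO[Si](c1ccccc1)(c1ccccc1)C(C)(C)C)C(=O)OO | intermediate
19 | (2R)-2-[(2S,3S)-3-acetyl-5-oxooxolan-2-yl]-3-{[(tert-butyldiphenylsilyl)oxy]methyl}but-3-enoic acid | O=C1C[C@H](C(C)=O)[C@H](O1)[C@@H](C(=C)CO[Si](c1ccccc1)(c1ccccc1)C(C)(C)C)C(=O)O | intermediate
20 | (tributylstannyl)methanol | CCCC[Sn](CCCC)(CCCC)CO | starting material
21 | tert-butyldimethyl[(tributylstannyl)methoxy]silane | CCCC[Sn](CCCC)(CCCC)CO[Si](C)(C)C(C)(C)C | intermediate
22 | acid chloride of 19 | O=C1C[C@H](C(C)=O)[C@H](O1)[C@@H](C(=C)CO[Si](c1ccccc1)(c1ccccc1)C(C)(C)C)C(=O)Cl | intermediate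
23 | (4S,5S)-4-acetyl-5-[(3R)-1-[(tert-butyldimethylsilyl)oxy]-4-{[(tert-butyldiphenylsilyl)oxy]methyl}-2-oxopent-4-en-3-yl]oxolan-2-one | O=C1C[C@H](C(C)=O)[C@H](O1)[C@@H](C(=C)CO[Si](c1ccccc1)(c1ccccc1)C(C)(C)C)C(=O)CO[Si](C)(C)C(C)(C)C | intermediate
24 | β-hydroxy ketone from ring closure of 23 (C10 carbinol, configuration at C10 not defined) | O=C1CC(O)(CO[Si](C)(C)C(C)(C)C)[C@H](C(=C)CO[Si](c2ccccc2)(c2ccccc2)C(C)(C)C)[C@H]2OC(=O)C[C@H]12 | intermediate
25 | lactone-fused cyclohex-9-en-8-one with CH2OTBS on C10 and the 5β-arm (H-5α, H-6β, H-7α) | O=C1C=C(CO[Si](C)(C)C(C)(C)C)[C@H](C(=C)CO[Si](c2ccccc2)(c2ccccc2)C(C)(C)C)[C@H]2OC(=O)C[C@H]12 | intermediate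
26 | lactone-fused cyclohex-9-en-8β-ol (H-8α), otherwise as 25 | O[C@@H]1C=C(CO[Si](C)(C)C(C)(C)C)[C@H](C(=C)CO[Si](c2ccccc2)(c2ccccc2)C(C)(C)C)[C@H]2OC(=O)C[C@H]12 | intermediate
27 | diiodomethane | ICI | starting material
28 | iodomethylzinc alkoxide of 26 | IC[Zn]O[C@@H]1C=C(CO[Si](C)(C)C(C)(C)C)[C@H](C(=C)CO[Si](c2ccccc2)(c2ccccc2)C(C)(C)C)[C@H]2OC(=O)C[C@H]12 | intermediate
29 | 9β,10β-methano carbinol with 8β-OH and 10α-CH2OTBS | O[C@@H]1[C@@H]3C[C@]3(CO[Si](C)(C)C(C)(C)C)[C@H](C(=C)CO[Si](c2ccccc2)(c2ccccc2)C(C)(C)C)[C@H]2OC(=O)C[C@H]12 | intermediate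
30 | 9β,10β-methano C8 ketone | O=C1[C@@H]3C[C@]3(CO[Si](C)(C)C(C)(C)C)[C@H](C(=C)CO[Si](c2ccccc2)(c2ccccc2)C(C)(C)C)[C@H]2OC(=O)C[C@H]12 | intermediate
31 | C8 ketone with 10β-methyl and 10α-CH2OTBS | O=C1C[C@@](C)(CO[Si](C)(C)C(C)(C)C)[C@H](C(=C)CO[Si](c2ccccc2)(c2ccccc2)C(C)(C)C)[C@H]2OC(=O)C[C@H]12 | intermediate
32 | C8 ketone with 10β-methyl and 10α-CH2OH | O=C1C[C@@](C)(CO)[C@H](C(=C)CO[Si](c2ccccc2)(c2ccccc2)C(C)(C)C)[C@H]2OC(=O)C[C@H]12 | intermediate
33 | C8 ketone with 10β-methyl and 10α-CHO | O=C1C[C@@](C)(C=O)[C@H](C(=C)CO[Si](c2ccccc2)(c2ccccc2)C(C)(C)C)[C@H]2OC(=O)C[C@H]12 | intermediate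
34 | C8 ketone with 10β-methyl and 10α-vinyl | O=C1C[C@@](C)(C=C)[C@H](C(=C)CO[Si](c2ccccc2)(c2ccccc2)C(C)(C)C)[C@H]2OC(=O)C[C@H]12 | intermediate
35 | 8β-alcohol with 10β-methyl and 10α-vinyl | O[C@@H]1C[C@@](C)(C=C)[C@H](C(=C)CO[Si](c2ccccc2)(c2ccccc2)C(C)(C)C)[C@H]2OC(=O)C[C@H]12 | intermediate
36 | 11-(dimethylaminomethyl) lactone of 35 (C11 configuration not defined) | O[C@@H]1C[C@@](C)(C=C)[C@H](C(=C)CO[Si](c2ccccc2)(c2ccccc2)C(C)(C)C)[C@H]2OC(=O)C(CN(C)C)[C@H]12 | intermediate
37 | trimethylammonium iodide from 36 | O[C@@H]1C[C@@](C)(C=C)[C@H](C(=C)CO[Si](c2ccccc2)(c2ccccc2)C(C)(C)C)[C@H]2OC(=O)C(C[N+](C)(C)C)[C@H]12.[I-] | intermediate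
38 | α-methylene lactone 8β-alcohol (C11=C13) | O[C@@H]1C[C@@](C)(C=C)[C@H](C(=C)CO[Si](c2ccccc2)(c2ccccc2)C(C)(C)C)[C@H]2OC(=O)C(=C)[C@H]12 | intermediate
39 | methyl (R)-3-hydroxy-2-methylpropanoate | COC(=O)[C@H](C)CO | starting material
40 | methyl (R)-3-[(tert-butyldimethylsilyl)oxy]-2-methylpropanoate | COC(=O)[C@H](C)CO[Si](C)(C)C(C)(C)C | intermediate
41 | (R)-3-[(tert-butyldimethylsilyl)oxy]-2-methylpropanoic acid | OC(=O)[C@H](C)CO[Si](C)(C)C(C)(C)C | intermediate
42 | bis-silyl ether of the target (8α-ester; O-TBS on the acyl group; O-TBDPS on C15) | C=C[C@]1(C)C[C@H](OC(=O)[C@H](C)CO[Si](C)(C)C(C)(C)C)[C@H]2C(=C)C(=O)O[C@@H]2[C@H]1C(=C)CO[Si](c1ccccc1)(c1ccccc1)C(C)(C)C | intermediate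
43 | target CNP0133858.1 | C=C[C@]1(C)C[C@H](OC(=O)[C@H](C)CO)[C@H]2C(=C)C(=O)O[C@@H]2[C@H]1C(=C)CO | target

## Step count and least certain steps

Total step count: 25. Longest linear sequence: 22 steps (steps 1–9, 11–21, 24 and 25).

**Step 14 (key step).** The most likely failure is slow methylene transfer to the trisubstituted C9=C10 alkene, which is flanked by the C5 arm and the silyloxymethyl group. The excess reagent then needed could cyclopropanate the arm alkene without direction, and zinc iodide could ionise the cyclopropylcarbinol. The fallback installs C14 by conjugate addition instead of a carbenoid. It sets out from 25: Me2CuLi with Me3SiCl in THF at −78 °C should add methyl to C10 along the axial (β) trajectory of the lactone-locked half-chair to give the silyl enol ether F1, and mild acidic hydrolysis of F1 returns the route at 31. Here the face is set by stereoelectronics and not by coordination, so the C10 configuration would have to be confirmed before going on.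

**Step 12.** The C5 hydrogen of 23 is α to the C10 ketone and allylic. Enolisation or enamine formation on that side could expel the lactone oxygen from C6 or move the arm alkene into conjugation, and aldol addition in the reverse sense (C1 onto C8) would give a regioisomeric enone. The fallback separates addition from dehydration: from 23, kinetic soft enolisation of the methyl ketone with (c-C6H11)2BCl and Et3N at −78 °C and intramolecular aldol addition would give 24, which is isolated and then dehydrated with the Burgess reagent to rejoin the route at 25.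

**Step 16.** The ketyl could cut the endocyclic C9–C10 bond instead, since that gives the more substituted radical and an enlarged ring, or the ketone could be reduced further. The fallback opens the ring by an ionic path whose regiochemistry is steric: from 30, Me3SiCl and NaI in MeCN at low temperature should add iodide to the unhindered C14 with cleavage of C9–C14, giving the γ-iodo ketone F2 (10β-CH2I), and n-Bu3SnH with a radical initiator reduces F2 to 31.

**Step 13.** Catalyst control may not override the substrate's preference for axial hydride delivery, which would give poor facial selectivity at C8. The fallback accepts the other epimer and inverts it: from 25, NaBH4 with CeCl3·7H2O in MeOH should give the 8α-alcohol F3; Mitsunobu reaction of F3 with 4-nitrobenzoic acid (PPh3, DIAD) gives the 8β-ester F4, and K2CO3 in MeOH cleaves F4 to rejoin the route at 26.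

**Step 11.** Transmetalation of the bulky silyloxymethyl group may be slow, which allows decarbonylation of the acylpalladium or butyl transfer, and ketene formation from the α-branched acid chloride would erode C5. The fallback builds C1 from a diazo carbon: from 19 through 22, Me3SiCHN2 gives the diazoketone F5, dilute aqueous acid in THF converts F5 with loss of nitrogen into the α-hydroxy ketone F6, and TBSCl with imidazole silylates F6 to rejoin the route at 23.

**Step 24.** The axial oxyphosphonium has anti-periplanar hydrogens at C7 and C9, so elimination can compete with substitution, and PPh3 can add to the methylene lactone. The fallback moves the inversion to a stage without the Michael acceptor and ends with a retentive acylation. From 35, Mitsunobu reaction with the more acidic 4-nitrobenzoic acid gives the 8α-ester F7, K2CO3 in MeOH gives the 8α-alcohol F8, the protocol of step 21 gives the α-methylene lactone F9, and Yamaguchi esterification of F9 with 41 (2,4,6-trichlorobenzoyl chloride, Et3N, DMAP) rejoins the route at 42.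

## Further compounds

F1 | step 14 | trimethylsilyl enol ether of 31 (C8–OSiMe3, C8=C9) | C[Si](C)(C)OC1=C[C@@](C)(CO[Si](C)(C)C(C)(C)C)[C@H](C(=C)CO[Si](c2ccccc2)(c2ccccc2)C(C)(C)C)[C@H]2OC(=O)C[C@H]12
F0 | step 12 | none | none
F2 | step 16 | γ-iodo ketone: C8 ketone with 10β-CH2I and 10α-CH2OTBS | O=C1C[C@@](CI)(CO[Si](C)(C)C(C)(C)C)[C@H](C(=C)CO[Si](c2ccccc2)(c2ccccc2)C(C)(C)C)[C@H]2OC(=O)C[C@H]12
F3 | step 13 | 8α-epimer of 26 | O[C@H]1C=C(CO[Si](C)(C)C(C)(C)C)[C@H](C(=C)CO[Si](c2ccccc2)(c2ccccc2)C(C)(C)C)[C@H]2OC(=O)C[C@H]12
F4 | step 13 | 8β-(4-nitrobenzoate) of 26 | O=C(O[C@@H]1C=C(CO[Si](C)(C)C(C)(C)C)[C@H](C(=C)CO[Si](c2ccccc2)(c2ccccc2)C(C)(C)C)[C@H]2OC(=O)C[C@H]12)c1ccc(cc1)[N+](=O)[O-]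
F5 | step 11 | diazoketone from 22 (C10 carbonyl, C1 diazo carbon) | O=C1C[C@H](C(C)=O)[C@H](O1)[C@@H](C(=C)CO[Si](c1ccccc1)(c1ccccc1)C(C)(C)C)C(=O)C=[N+]=[N-]
F6 | step 11 | α-hydroxy ketone (desilyl 23) | O=C1C[C@H](C(C)=O)[C@H](O1)[C@@H](C(=C)CO[Si](c1ccccc1)(c1ccccc1)C(C)(C)C)C(=O)CO
F7 | step 24 | 8α-(4-nitrobenzoate) from 35 | O=C(O[C@H]1C[C@@](C)(C=C)[C@H](C(=C)CO[Si](c2ccccc2)(c2ccccc2)C(C)(C)C)[C@H]2OC(=O)C[C@H]12)c1ccc(cc1)[N+](=O)[O-]
F8 | step 24 | 8α-epimer of 35 | O[C@H]1C[C@@](C)(C=C)[C@H](C(=C)CO[Si](c2ccccc2)(c2ccccc2)C(C)(C)C)[C@H]2OC(=O)C[C@H]12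
F9 | step 24 | 8α-epimer of 38 | O[C@H]1C[C@@](C)(C=C)[C@H](C(=C)CO[Si](c2ccccc2)(c2ccccc2)C(C)(C)C)[C@H]2OC(=O)C(=C)[C@H]12
A1 | alternative 1 | open-chain aldehyde for the carbonyl-ene closure (C6 formyl, 8α-OTBS, C10 methyl and vinyl, 2-methylpropenyl on C10) | C=C[C@@](C)(C=C(C)C)C[C@H](O[Si](C)(C)C(C)(C)C)[C@@H](CC(=O)OC)C=O
A2 | alternative 1 | cyclohexanol with C5 isopropenyl, C6 hydroxyl, C7 ester arm, C8 silyl ether | C=C[C@]1(C)C[C@H](O[Si](C)(C)C(C)(C)C)[C@@H](CC(=O)OC)[C@H](O)[C@H]1C(C)=C
A3 | alternative 2 | (Z)-allylic bromide aldehyde for the chromium cascade | COC(=O)/C(CBr)=C/[C@@H](O[Si](C)(C)C(C)(C)C)C[C@@](C)(C=C)[C@@H](C=O)C(=C)CO[Si](c1ccccc1)(c1ccccc1)C(C)(C)C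
A4 | alternative 2 | trans-fused α-methylene lactone with C8 and C15 silyl ethers | C=C[C@]1(C)C[C@H](O[Si](C)(C)C(C)(C)C)[C@H]2C(=C)C(=O)O[C@@H]2[C@H]1C(=C)CO[Si](c1ccccc1)(c1ccccc1)C(C)(C)C
A5 | alternative 3 | lactone with C8 silyl enol ether and (Z)-allylsilane on C5 | C=C(O[Si](C)(C)C)[C@H]1CC(=O)O[C@@H]1[C@@H](C(=C)CO[Si](c1ccccc1)(c1ccccc1)C(C)(C)C)/C(C)=C\C[Si](C)(C)C
A6 | alternative 3 | trans-fused lactone cyclohexanone with C8 ketone and C10 methyl and vinyl | C=C[C@]1(C)CC(=O)[C@H]2CC(=O)O[C@@H]2[C@H]1C(=C)CO[Si](c1ccccc1)(c1ccccc1)C(C)(C)C
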